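## Retrosynthetic overview

1. Target 13 ⇐ angeloylation of the C2 alcohol of bis-epoxide 12.
2. 12 ⇐ triene alcohol 10 by one single-flask double epoxidation that closes both oxiranes: C3–C4 directed by C2–OH, C10–C11 under chiral-ketone control.
3. 10 ⇐ enone 9 (Luche reduction) ⇐ allyl carbinol 7 (angeloylation, cross-metathesis to the prenyl group) ⇐ enal 6 by Brown allylation (sets C8).
4. 6 ⇐ (R)-carvone 1 by α′-hydroxylation/angeloylation (sets C1), ene chlorination and N-oxide oxidation of the isopropenyl methyl.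
5. Ring order: the cyclohexane ring is carried from carvone; the ring oxirane forms first and the side-chain oxirane second, both within step 8.

Assumption: bisabolane numbering is used (ring C1–C6: C1 and C2 ester carbons, C3 bears methyl C15, C6 bears the side chain C7(=C14H2)–C8–C9–C10–C11(C12)(C13)); angelate = (Z)-2-methylbut-2-enoate; angelic anhydride, the Davis oxaziridine, (−)-Ipc2B(allyl) and the Shi ketone are bought.

## Route

Step 1
Reactants: 1 (R)-(−)-carvone
Product: 4 (1S,6S)-3-methyl-2-oxo-6-(prop-1-en-2-yl)cyclohex-3-en-1-yl angelate, via potassium dienolate 2 (not isolated), via potassium alkoxide 3 (not isolated)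
Conditions: KN(SiMe3)2 (1.1 equiv), THF, −78 °C; 2-(phenylsulfonyl)-3-phenyloxaziridine (1.3 equiv), −78 °C; angelic anhydride (1.6 equiv), −78 → −20 °C; aq NH4Cl
Reagents that add atoms: 2-(phenylsulfonyl)-3-phenyloxaziridine (Davis oxaziridine), O=S(=O)(N1OC1c1ccccc1)c1ccccc1; angelic anhydride, C/C=C(/C)C(=O)OC(=O)/C(C)=C\C
Why: Kinetic α′-deprotonation gives the cross-conjugated dienolate, Davis enolate hydroxylation delivers oxygen anti to the neighbouring isopropenyl group (trans, 1S), and the alkoxide is O-acylated in situ without a nucleophilic catalyst that would isomerise angelate to tiglate.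

Step 2
Reactants: 4 (1S,6S)-3-methyl-2-oxo-6-(prop-1-en-2-yl)cyclohex-3-en-1-yl angelate
Product: 5 (1S,6S)-6-(3-chloroprop-1-en-2-yl)-3-methyl-2-oxocyclohex-3-en-1-yl angelate
Conditions: Ca(OCl)2 (0.6 equiv), solid CO2, CH2Cl2/H2O, 0 °C
Reagents that add atoms: calcium hypochlorite Ca(OCl)2, [Ca+2].[O-]Cl.[O-]Cl
Why: Ene-type allylic chlorination by HOCl attacks only the electron-rich 1,1-disubstituted isopropenyl alkene (as carvone gives 10-chlorocarvone), the enone and angelate alkenes being electron-poor, and no stereocentre is touched.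

Step 3
Reactants: 5 (1S,6S)-6-(3-chloroprop-1-en-2-yl)-3-methyl-2-oxocyclohex-3-en-1-yl angelate
Product: 6 (1S,6S)-3-methyl-2-oxo-6-(3-oxoprop-1-en-2-yl)cyclohex-3-en-1-yl angelate
Conditions: N-methylmorpholine N-oxide (4 equiv), KI (0.1 equiv), MeCN, 40 °C
Reagents that add atoms: N-methylmorpholine N-oxide, C[N+]1([O-])CCOCC1
Why: Ganem-type N-oxide oxidation (Kornblum family): iodide-catalysed SN2 O-alkylation of the N-oxide by the allylic halide, then elimination of N-methylmorpholine, gives the 2-substituted acrolein under nearly neutral conditions without changing a stereocentre.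

Step 4
Reactants: 6 (1S,6S)-3-methyl-2-oxo-6-(3-oxoprop-1-en-2-yl)cyclohex-3-en-1-yl angelate
Product: 7 (1S,6S)-6-[(3S)-3-hydroxyhexa-1,5-dien-2-yl]-3-methyl-2-oxocyclohex-3-en-1-yl angelate
Conditions: (−)-Ipc2B(allyl) (1.2 equiv), Et2O, −78 °C; then pH 7 phosphate buffer, 30% H2O2, MeOH, 0 °C
Reagents that add atoms: (−)-B-allyldiisopinocampheylborane (from (+)-α-pinene), C=CCB([C@@H]1C[C@@H]2C[C@H]([C@H]1C)C2(C)C)[C@@H]1C[C@@H]2C[C@H]([C@H]1C)C2(C)C
Why: Brown asymmetric allylboration through a closed chair (Zimmerman–Traxler) transition state is aldehyde-selective at −78 °C, and this reagent enantiomer gives the 8S carbinol under reagent control (same sense as for benzaldehyde and acrolein).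

Step 5
Reactants: 7 (1S,6S)-6-[(3S)-3-hydroxyhexa-1,5-dien-2-yl]-3-methyl-2-oxocyclohex-3-en-1-yl angelate
Product: 8 (1S,6S)-6-[(3S)-3-(angeloyloxy)hexa-1,5-dien-2-yl]-3-methyl-2-oxocyclohex-3-en-1-yl angelate
Conditions: angelic acid (2.5 equiv), 2,4,6-trichlorobenzoyl chloride (2.5 equiv), Et3N (5 equiv), PhMe, rt; then 7, 75 °C
Reagents that add atoms: angelic acid, C/C=C(/C)C(=O)O
Why: Yamaguchi-type mixed-anhydride esterification without DMAP is the established way to make angelates of secondary alcohols without Z-to-E isomerisation, and C8 keeps its configuration because only the O–H bond reacts.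

Step 6
Reactants: 8 (1S,6S)-6-[(3S)-3-(angeloyloxy)hexa-1,5-dien-2-yl]-3-methyl-2-oxocyclohex-3-en-1-yl angelate
Product: 9 (1S,6S,8S)-1,8-bis(angeloyloxy)bisabola-3,7(14),10-trien-2-one
Conditions: second-generation Grubbs catalyst RuCl2(=CHPh)(PCy3)(H2IMes) (5 mol %), 2-methyl-2-butene/CH2Cl2 (1:1), 40 °C, sealed tube
Reagents that add atoms: 2-methyl-2-butene, CC=C(C)C
Why: Olefin cross-metathesis with excess 2-methyl-2-butene turns only the monosubstituted vinyl group into the prenyl alkene, because the 1,1-disubstituted C7=C14, the enone and the angelate alkenes are too hindered or electron-poor to enter the catalytic cycle.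

Step 7
Reactants: 9 (1S,6S,8S)-1,8-bis(angeloyloxy)bisabola-3,7(14),10-trien-2-one
Product: 10 (1S,2S,6S,8S)-1,8-bis(angeloyloxy)bisabola-3,7(14),10-trien-2-ol
Conditions: NaBH4 (1.0 equiv), CeCl3·7H2O (1.1 equiv), MeOH, −78 °C; aq NH4Cl
Reagents that add atoms: none
Why: Luche reduction gives clean 1,2-reduction with axial hydride delivery on the half-chair that has the C1 and C6 substituents equatorial (as carvone gives cis-carveol), so C2–OH ends equatorial, trans to C1–O and cis to the side chain.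

Step 8
Reactants: 10 (1S,2S,6S,8S)-1,8-bis(angeloyloxy)bisabola-3,7(14),10-trien-2-ol
Product: 12 (1S,2R,3R,4S,6S,8S,10R)-1,8-bis(angeloyloxy)-3,4:10,11-diepoxybisabol-7(14)-en-2-ol, via ring monoepoxide 11 (not isolated)
Conditions: VO(acac)2 (3 mol %), t-BuOOH (1.3 equiv, decane), PhMe, 0 °C → rt; then same flask: MeCN/CH2(OMe)2 (1:2), aq Na2B4O7/Na2EDTA buffer, Bu4NHSO4 (5 mol %), Shi ketone 1,2:4,5-di-O-isopropylidene-β-D-erythro-2,3-hexodiulo-2,6-pyranose (C12H18O6, 30 mol %), Oxone (2KHSO5·KHSO4·K2SO4, 1.5 equiv) and K2CO3 (6 equiv) added over 2 h, 0 °C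
Reagents that add atoms: tert-butyl hydroperoxide, CC(C)(C)OO; potassium peroxymonosulfate (active part of Oxone), [K+].[O-]S(=O)(=O)OO
Why: Proposed new method: both oxiranes are closed in one flask by two orthogonal, individually known oxygen transfers run back to back without work-up — first the Sharpless–Michaelson hydroxyl-directed epoxidation, in which the C2 vanadate ester of the pentavalent vanadium tert-butylperoxo complex delivers oxygen to the C3=C4 face syn to C2–OH (3R,4S) and leaves the unactivated C10=C11 and the C7=C14 alkene (allylic oxygen esterified) alone, then the Shi asymmetric epoxidation, in which the dioxirane of the D-fructose ketone attacks the only remaining electron-rich alkene through the spiro transition state that gives R epoxides from trisubstituted olefins (10R), while EDTA sequesters vanadium and leftover t-BuOOH is inert; the closest precedents are VO(acac)2/t-BuOOH epoxidation of cis-carveol and Shi epoxidation of prenyl groups in polyenes bearing allylic esters.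

Step 9
Reactants: 12 (1S,2R,3R,4S,6S,8S,10R)-1,8-bis(angeloyloxy)-3,4:10,11-diepoxybisabol-7(14)-en-2-ol
Product: 13 (1S,2R,3S,4S,6S,8S,10R)-1,2,8-tris(angeloyloxy)-3,4:10,11-diepoxybisabol-7(14)-ene (CNP0258231.3)
Conditions: LiN(SiMe3)2 (1.2 equiv), THF, −78 °C; angelic anhydride (2 equiv), −78 → −20 °C
Reagents that add atoms: angelic anhydride, C/C=C(/C)C(=O)OC(=O)/C(C)=C\C
Why: Acylation of the lithium alkoxide with the anhydride at low temperature gives the hindered angelate without Z/E isomerisation; the alkoxide is syn to the oxirane so no Payne rearrangement is possible, and any 1,2-acyl shift converges on the same triester.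

## Compound list

1 | (R)-(−)-carvone | C=C(C)[C@@H]1CC=C(C)C(=O)C1 | starting material
2 | potassium (3R)-6-methyl-3-(prop-1-en-2-yl)cyclohexa-1,5-dien-1-olate (kinetic dienolate) | C=C(C)[C@@H]1CC=C(C)C([O-])=C1.[K+] | intermediate
3 | potassium (1S,6S)-3-methyl-2-oxo-6-(prop-1-en-2-yl)cyclohex-3-en-1-olate | C=C(C)[C@@H]1CC=C(C)C(=O)[C@H]1[O-].[K+] | intermediate
4 | (1S,6S)-3-methyl-2-oxo-6-(prop-1-en-2-yl)cyclohex-3-en-1-yl angelate (trans-6-angeloyloxycarvone) | C=C(C)[C@@H]1CC=C(C)C(=O)[C@H]1OC(=O)/C(C)=C\C | intermediate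
5 | (1S,6S)-6-(3-chloroprop-1-en-2-yl)-3-methyl-2-oxocyclohex-3-en-1-yl angelate | C=C(CCl)[C@@H]1CC=C(C)C(=O)[C@H]1OC(=O)/C(C)=C\C | intermediate
6 | (1S,6S)-3-methyl-2-oxo-6-(3-oxoprop-1-en-2-yl)cyclohex-3-en-1-yl angelate | C=C(C=O)[C@@H]1CC=C(C)C(=O)[C@H]1OC(=O)/C(C)=C\C | intermediate
7 | (1S,6S)-6-[(3S)-3-hydroxyhexa-1,5-dien-2-yl]-3-methyl-2-oxocyclohex-3-en-1-yl angelate | C=C([C@H](CC=C)O)[C@@H]1CC=C(C)C(=O)[C@H]1OC(=O)/C(C)=C\C | intermediate
8 | (1S,6S)-6-[(3S)-3-(angeloyloxy)hexa-1,5-dien-2-yl]-3-methyl-2-oxocyclohex-3-en-1-yl angelate | C=C([C@H](CC=C)OC(=O)/C(C)=C\C)[C@@H]1CC=C(C)C(=O)[C@H]1OC(=O)/C(C)=C\C | intermediate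
9 | (1S,6S,8S)-1,8-bis(angeloyloxy)bisabola-3,7(14),10-trien-2-one | C=C([C@H](CC=C(C)C)OC(=O)/C(C)=C\C)[C@@H]1CC=C(C)C(=O)[C@H]1OC(=O)/C(C)=C\C | intermediate
10 | (1S,2S,6S,8S)-1,8-bis(angeloyloxy)bisabola-3,7(14),10-trien-2-ol (C2–OH trans to C1–O, cis to side chain) | C=C([C@H](CC=C(C)C)OC(=O)/C(C)=C\C)[C@@H]1CC=C(C)[C@H](O)[C@H]1OC(=O)/C(C)=C\C | intermediate
11 | (1S,2R,3R,4S,6S,8S)-1,8-bis(angeloyloxy)-3,4-epoxybisabola-7(14),10-dien-2-ol (oxirane syn to C2–OH) | C=C([C@H](CC=C(C)C)OC(=O)/C(C)=C\C)[C@@H]1C[C@@H]2O[C@]2(C)[C@H](O)[C@H]1OC(=O)/C(C)=C\C | intermediate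
12 | (1S,2R,3R,4S,6S,8S,10R)-1,8-bis(angeloyloxy)-3,4:10,11-diepoxybisabol-7(14)-en-2-ol | C=C([C@H](C[C@H]1OC1(C)C)OC(=O)/C(C)=C\C)[C@@H]1C[C@@H]2O[C@]2(C)[C@H](O)[C@H]1OC(=O)/C(C)=C\C | intermediate
13 | (1S,2R,3S,4S,6S,8S,10R)-1,2,8-tris(angeloyloxy)-3,4:10,11-diepoxybisabol-7(14)-ene (CNP0258231.3) | C=C([C@H](C[C@H]1OC1(C)C)OC(=O)/C(C)=C\C)[C@@H]1C[C@@H]2O[C@]2(C)[C@H](OC(=O)/C(C)=C\C)[C@H]1OC(=O)/C(C)=C\C | target

## Step count and risks

Total steps: 9. Longest linear sequence: 9 steps from (R)-carvone 1; the route is fully linear.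

Three steps most likely to fail:

**Step 8 (one-flask double epoxidation).** Vanadium or peroxide residues may disturb the dioxirane stage, the Shi stage may give imperfect selectivity at C10 against the C8 stereocentre, and the pH 10.5 medium may shift the C1 angelate to C2 (harmless, since step 9 converges). Fallback: set out from enone 9, whose ring alkene is still deactivated by conjugation. Shi epoxidation with the same ketone can then only reach C10=C11 and gives (1S,6S,8S,10R)-1,8-bis(angeloyloxy)-10,11-epoxybisabola-3,7(14)-dien-2-one F1. NaBH4/CeCl3·7H2O reduction gives (1S,2S,6S,8S,10R)-1,8-bis(angeloyloxy)-10,11-epoxybisabola-3,7(14)-dien-2-ol F2, and a separate VO(acac)2/t-BuOOH epoxidation of this isolated alcohol comes back to the route at 12.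

**Step 1 (one-pot hydroxylation/angeloylation).** Risks are modest trans selectivity, enolate addition to the sulfonimine by-product, and enolisation of the α-ketol alkoxide before it is acylated. Fallback: set out from 1 and make the oxygen and the ester in separate, isolable stages. LiN(iPr)2/Me3SiCl gives [(3R)-6-methyl-3-(prop-1-en-2-yl)cyclohexa-1,5-dien-1-yl]oxy(trimethyl)silane F3. Rubottom oxidation (mCPBA, NaHCO3, then dilute HCl) gives (5S,6S)-6-hydroxy-2-methyl-5-(prop-1-en-2-yl)cyclohex-2-en-1-one F4, whose cis epimer can be equilibrated or separated. Esterification with the angelic acid/2,4,6-trichlorobenzoyl chloride mixed anhydride comes back to the route at 4.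

**Step 3 (chloride to enal).** Displacement at the hindered 2-substituted allyl chloride may be slow, and amine base can isomerise the exo-methylene enal into conjugation. Fallback: set out from 4 and bypass chloride 5 by direct allylic C–H oxidation. SeO2 (cat.)/t-BuOOH in CH2Cl2 hydroxylates the isopropenyl methyl to (1S,6S)-6-(3-hydroxyprop-1-en-2-yl)-3-methyl-2-oxocyclohex-3-en-1-yl angelate F5, and MnO2 oxidation of this allylic alcohol comes back to the route at 6.

## Further compounds

F1 | step 8 | (1S,6S,8S,10R)-1,8-bis(angeloyloxy)-10,11-epoxybisabola-3,7(14)-dien-2-one | C=C([C@H](C[C@H]1OC1(C)C)OC(=O)/C(C)=C\C)[C@@H]1CC=C(C)C(=O)[C@H]1OC(=O)/C(C)=C\C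
F2 | step 8 | (1S,2S,6S,8S,10R)-1,8-bis(angeloyloxy)-10,11-epoxybisabola-3,7(14)-dien-2-ol | C=C([C@H](C[C@H]1OC1(C)C)OC(=O)/C(C)=C\C)[C@@H]1CC=C(C)[C@H](O)[C@H]1OC(=O)/C(C)=C\C
F3 | step 1 | [(3R)-6-methyl-3-(prop-1-en-2-yl)cyclohexa-1,5-dien-1-yl]oxy(trimethyl)silane | C=C(C)[C@@H]1CC=C(C)C(O[Si](C)(C)C)=C1
F4 | step 1 | (5S,6S)-6-hydroxy-2-methyl-5-(prop-1-en-2-yl)cyclohex-2-en-1-one | C=C(C)[C@@H]1CC=C(C)C(=O)[C@H]1O
F5 | step 3 | (1S,6S)-6-(3-hydroxyprop-1-en-2-yl)-3-methyl-2-oxocyclohex-3-en-1-yl angelate | C=C(CO)[C@@H]1CC=C(C)C(=O)[C@H]1OC(=O)/C(C)=C\C
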